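**Retrosynthetic overview**
1. 26 ⇐ 25 by loss of 14 benzyl groups. 25 ⇐ 24 by reductive removal of a temporary C4–O bond in the lower unit, which carries a chiral auxiliary.
2. 24 ⇐ O,S-acetal 14 + (Z)-2-alkoxyvinyl gallate 21. An auxiliary-controlled oxa-Povarov [4+2] annulation closes the lower pyran ring (ring F), makes C2–C3 and C4–C4a together, and brings in C3, C4, the lower gallate and both lower stereocentres.
3. Enabling feature: the lower A ring (ring D) is a phloroglucinol ring with a local twofold axis through C6 (the interflavan carbon) and C8a–O1. Its two CH carbons (later C4a and C8) are equivalent and each is ortho/para to three oxygens, and O1 is the only oxygen para to C6, so a cation built on O1 can close only to the 4→6 isomer.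
4. 14 ⇐ phenol 10 ⇐ 4β-selective Friedel–Crafts union of the epicatechin-derived C4 electrophile 6 with phloroglucinol diether 8. This is done before ring F exists, so no 4→8/4→6 competition arises.
5. Ring order: rings A, B and C come intact from (–)-epicatechin 1, ring D is attached in step 6, ring E arrives with C2 in step 9, and ring F is formed last in step 13.

Key step: step 13

Assumption: the sense of induction of the 2-phenylcyclohexyl auxiliary in step 13 is assigned from the s-trans enol ether/phenyl-shielding model; if a model run shows the opposite sense, the equally available (1R,2S)-alcohol replaces 15 and nothing else changes.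

**Step 1**
Reactants: 1 (–)-epicatechin
Product: 2 5,7,3',4'-tetra-O-benzyl-(–)-epicatechin
Conditions: BnBr (4.4 equiv), K2CO3, DMF, 0 °C to rt
Reagents that add atoms: benzyl bromide, BrCc1ccccc1
Why: Williamson etherification under carbonate conditions reaches only the four acidic phenols and leaves the secondary 3-OH and both stereocentres untouched.

**Step 2**
Reactants: 2 5,7,3',4'-tetra-O-benzyl-(–)-epicatechin
Product: 3 5,7,3',4'-tetra-O-benzyl-4β-(2-ethoxyethoxy)epicatechin (2,3-cis, 3,4-trans)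
Conditions: DDQ, 2-ethoxyethanol, CH2Cl2, rt
Reagents that add atoms: 2-ethoxyethanol, CCOCCO
Why: In this DDQ benzylic oxidation, hydride loss from C4 gives the A-ring-stabilised cation, which the alcohol traps from the β face, anti to the 2-aryl and 3-OH groups.

**Step 3**
Reactants: 4 3,4,5-tris(benzyloxy)benzoic acid
Product: 5 3,4,5-tris(benzyloxy)benzoyl chloride
Conditions: (COCl)2, cat. DMF, CH2Cl2, 0 °C to rt
Reagents that add atoms: oxalyl chloride, ClC(=O)C(=O)Cl
Why: DMF-catalysed (Vilsmeier-type) conversion of an acid into its chloride does not affect benzyl ethers.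

**Step 4**
Reactants: 3 5,7,3',4'-tetra-O-benzyl-4β-(2-ethoxyethoxy)epicatechin; 5 3,4,5-tris(benzyloxy)benzoyl chloride
Product: 6 5,7,3',4'-tetra-O-benzyl-4β-(2-ethoxyethoxy)epicatechin 3-O-[3,4,5-tris(benzyloxy)benzoate]
Conditions: Et3N, DMAP, CH2Cl2, rt
Reagents that add atoms: none
Why: DMAP-catalysed acylation of the only free hydroxyl touches no stereocentre, and the 4β-ether is stable to base.

**Step 5**
Reactants: 7 3,5-bis(benzyloxy)phenol
Product: 8 [3,5-bis(benzyloxy)phenoxy]triisopropylsilane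
Conditions: TIPSCl, imidazole, DMF, rt
Reagents that add atoms: triisopropylsilyl chloride, CC(C)[Si](Cl)(C(C)C)C(C)C
Why: Imidazole-promoted silylation installs a bulky group that marks the oxygen that becomes O1 and shields both carbons ortho to it.

**Step 6**
Reactants: 6 the 4β-(2-ethoxyethoxy) gallate; 8 [3,5-bis(benzyloxy)phenoxy]triisopropylsilane (3 equiv)
Product: 9 4β-[2,6-bis(benzyloxy)-4-(triisopropylsilyloxy)phenyl]-5,7,3',4'-tetra-O-benzylepicatechin 3-O-[3,4,5-tris(benzyloxy)benzoate]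
Conditions: TMSOTf (0.3 equiv), CH2Cl2, −78 to −40 °C
Reagents that add atoms: none
Why: In this Friedel–Crafts arylation the flavan-4-yl cation, held on its α face by the 3-O-acyl group, is attacked from the β face (3,4-trans) by the carbon of 8 para to the silyloxy group, because the two carbons ortho to OTIPS are shielded.

**Step 7**
Reactants: 9 the TIPS ether
Product: 10 4β-[2,6-bis(benzyloxy)-4-hydroxyphenyl]-5,7,3',4'-tetra-O-benzylepicatechin 3-O-[3,4,5-tris(benzyloxy)benzoate]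
Conditions: TBAF, AcOH, THF, 0 °C
Reagents that add atoms: none
Why: Fluoride cleaves only the Si–O bond, and the acetic acid buffer protonates the phenoxide so that the gallate ester is not attacked.

**Step 8**
Reactants: 11 3,4-bis(benzyloxy)benzyl chloride
Product: 12 3,4-bis(benzyloxy)benzyl phenyl sulfide
Conditions: PhSH, K2CO3, DMF, rt
Reagents that add atoms: thiophenol, Sc1ccccc1
Why: This is an SN2 thioetherification of a benzylic chloride by thiophenolate.

**Step 9**
Reactants: 12 3,4-bis(benzyloxy)benzyl phenyl sulfide (1.5 equiv); 10 the phenol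
Product: 14 O,S-acetal, the ring-D oxygen of 10 carrying CH(SPh)[3,4-bis(benzyloxy)phenyl] (both epimers at the acetal carbon), via α-chloro-3,4-bis(benzyloxy)benzyl phenyl sulfide 13 (not isolated)
Conditions: (i) 12, NCS, toluene, 0 °C to rt, succinimide filtered off; (ii) filtrate added to 10, Cs2CO3, DMF, 0 °C to rt; Et3N-deactivated silica
Reagents that add atoms: N-chlorosuccinimide, O=C1CCC(=O)N1Cl (supplies the chlorine of 13, which is lost again on the way to 14)
Why: NCS α-chlorination of the sulfide (Pummerer-type, via the chlorosulfonium salt) is followed by O-alkylation of the unhindered phenoxide, the reaction type of methylthiomethyl ether formation, and the mixed acetal centre does not matter because it becomes planar in step 13.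

**Step 10**
Reactants: 15 (1S,2R)-(+)-trans-2-phenylcyclohexanol
Product: 17 allyl (1S,2R)-2-phenylcyclohexyl ether, via sodium (1S,2R)-2-phenylcyclohexanolate 16 (not isolated)
Conditions: NaH, THF–DMF, 0 °C; allyl bromide, cat. Bu4NI, rt
Reagents that add atoms: allyl bromide, C=CCBr; sodium hydride, [H-].[Na+] (sodium of 16 only)
Why: Williamson etherification keeps the C–O bond of the carbinol centre intact, so its configuration is retained.

**Step 11**
Reactants: 17 allyl (1S,2R)-2-phenylcyclohexyl ether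
Product: 19 2-[(1S,2R)-2-phenylcyclohexyloxy]acetaldehyde, via the secondary ozonide (3-substituted 1,2,4-trioxolane) 18 (not isolated)
Conditions: O3, CH2Cl2, −78 °C; Me2S, −78 °C to rt
Reagents that add atoms: ozone, [O-][O+]=O
Why: Ozonolysis with reductive work-up cleaves only the terminal alkene, since the phenyl ring and the ether are inert at −78 °C.

**Step 12**
Reactants: 19 2-[(1S,2R)-2-phenylcyclohexyloxy]acetaldehyde; 5 3,4,5-tris(benzyloxy)benzoyl chloride
Product: 21 (Z)-2-[(1S,2R)-2-phenylcyclohexyloxy]vinyl 3,4,5-tris(benzyloxy)benzoate, via the potassium (Z)-enolate 20 (not isolated)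
Conditions: KHMDS, THF, −78 °C (19 added to the base); then 5, −78 to 0 °C
Reagents that add atoms: potassium hexamethyldisilazide, C[Si](C)(C)[N-][Si](C)(C)C.[K+] (potassium of 20 only)
Why: Deprotonation gives the potassium-chelated (Z)-enolate, whose hard oxygen is acylated by the acid chloride (enolate O-acylation), so chelation fixes the cis-1,2-dioxygenated alkene geometry.

**Step 13**
Reactants: 14 the O,S-acetal; 21 the (Z)-2-alkoxyvinyl gallate (3 equiv)
Product: 24 per-O-benzyl epicatechin-3-O-gallate-(4β→6)-[4-((1S,2R)-2-phenylcyclohexyloxy)epicatechin-3-O-gallate], lower unit 2,3-cis-3,4-cis, via the (E)-aryl oxocarbenium triflate 22 (not isolated), via the alkoxycarbenium triflate 23 (not isolated)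
Conditions: AgOTf (1.5 equiv), 2,6-di-tert-butyl-4-methylpyridine (DTBMP, 2 equiv), 4 Å MS, CH2Cl2–toluene, 5 mM in 14, −78 to −30 °C, dark
Reagents that add atoms: silver triflate, [Ag+].[O-]S(=O)(=O)C(F)(F)F (triflate counter-ion of 22 and 23 only)
Why: Proposed new method: Ag(I) pulls the soft thiolate off O,S-acetal 14 (both epimers converge) and leaves every hard C–O bond alone, giving the (E)-aryl oxocarbenium ion 22, a cationic 2-oxadiene made of C4a=C8a–O1=C2. The ether oxygen of 21 is a stronger donor than its acyloxy oxygen, so the gallate-bearing carbon attacks C2 (C2–C3 bond) and the charge moves to the auxiliary-bearing carbon in 23, which is captured by the ring-D CH ortho to O1 in a 6-exo-trig Friedel–Crafts closure of the pyran ring (C4–C4a bond) with DTBMP taking the proton, overall a stepwise inverse-demand [4+2]. The closest known reaction types are the oxa-Povarov reaction of aryl oxocarbenium ions with alkenes, the Lewis-acid-promoted hetero-[4+2] cycloaddition of chiral 2-(acyloxy)vinyl ethers and the Ag(I) activation of benzylic flavan thioethers, and what is new is their union with a 1,2-dioxygenated alkene under auxiliary control. C3 is set by the auxiliary: A(1,3) strain holds the Z-enol ether s-trans, the phenyl ring of the (1S,2R)-2-phenylcyclohexyl group covers one π-face, and C2 bonds to the open face, which corresponds to 3R. C2 is set by the approach: the alkoxy donor lies endo under the aryloxy π-system of the E-cation, as in Povarov reactions of cis-enol ethers, so the Z geometry is carried into the 2,3-cis (2R) and 3,4-cis relationships, and the C4 centre does not matter because step 14 erases it. Site selectivity is secured because rotation about the interflavan bond interchanges the two ring-D CH carbons and the ortho oxygens are benzylated, so only the 4→6 skeleton can form, and chemoselectivity is secured by excess 21, high dilution of 14 and the inertness of the hard C4–O bond of 24 to buffered Ag(I).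

**Step 14**
Reactants: 24 the 4-alkoxy dimer
Product: 25 per-O-benzyl epicatechin-3-O-gallate-(4β→6)-epicatechin-3-O-gallate (14 benzyl ethers)
Conditions: Et3SiH (10 equiv), TMSOTf (0.2 equiv), CH2Cl2, −78 to −40 °C
Reagents that add atoms: none
Why: In this ionic hydrogenation the silyl triflate ionises only the C4–O bond benzylic to the trioxygenated ring D and the silane delivers hydride to C4, while C2 and C3 are not involved, the auxiliary leaves as its silyl ether, and the conditions match those under which the interflavan bond was made in step 6.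

**Step 15**
Reactants: 25 the per-O-benzyl dimer
Product: 26 procyanidin B-5 3,3'-di-O-gallate
Conditions: H2 (1 atm), 20% Pd(OH)2/C, THF–MeOH–H2O, rt; filtration, lyophilisation
Reagents that add atoms: none
Why: Neutral hydrogenolysis removes all 14 benzyl ethers while the esters, the interflavan bond and the five stereocentres persist.

**Compound list**
1 | (–)-epicatechin (2R,3R) | O[C@@H]1Cc2c(O)cc(O)cc2O[C@@H]1c1ccc(O)c(O)c1 | starting material
2 | 5,7,3',4'-tetra-O-benzyl-(–)-epicatechin | O[C@@H]1Cc2c(OCc3ccccc3)cc(OCc3ccccc3)cc2O[C@@H]1c1ccc(OCc2ccccc2)c(OCc2ccccc2)c1 | intermediate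
3 | 5,7,3',4'-tetra-O-benzyl-4β-(2-ethoxyethoxy)epicatechin | O[C@@H]1[C@@H](OCCOCC)c2c(OCc3ccccc3)cc(OCc3ccccc3)cc2O[C@@H]1c1ccc(OCc2ccccc2)c(OCc2ccccc2)c1 | intermediate
4 | 3,4,5-tris(benzyloxy)benzoic acid | OC(=O)c1cc(OCc2ccccc2)c(OCc2ccccc2)c(OCc2ccccc2)c1 | starting material
5 | 3,4,5-tris(benzyloxy)benzoyl chloride | ClC(=O)c1cc(OCc2ccccc2)c(OCc2ccccc2)c(OCc2ccccc2)c1 | intermediate
6 | 5,7,3',4'-tetra-O-benzyl-4β-(2-ethoxyethoxy)epicatechin 3-O-[3,4,5-tris(benzyloxy)benzoate] | O=C(O[C@@H]1[C@@H](OCCOCC)c2c(OCc3ccccc3)cc(OCc3ccccc3)cc2O[C@@H]1c1ccc(OCc2ccccc2)c(OCc2ccccc2)c1)c1cc(OCc2ccccc2)c(OCc2ccccc2)c(OCc2ccccc2)c1 | intermediate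
7 | 3,5-bis(benzyloxy)phenol | Oc1cc(OCc2ccccc2)cc(OCc2ccccc2)c1 | starting material
8 | [3,5-bis(benzyloxy)phenoxy]triisopropylsilane | CC(C)[Si](Oc1cc(OCc2ccccc2)cc(OCc2ccccc2)c1)(C(C)C)C(C)C | intermediate
9 | 4β-[2,6-bis(benzyloxy)-4-(triisopropylsilyloxy)phenyl]-5,7,3',4'-tetra-O-benzylepicatechin 3-O-[3,4,5-tris(benzyloxy)benzoate] | O=C(O[C@@H]1[C@@H](c2c(OCc3ccccc3)cc(O[Si](C(C)C)(C(C)C)C(C)C)cc2OCc3ccccc3)c2c(OCc3ccccc3)cc(OCc3ccccc3)cc2O[C@@H]1c1ccc(OCc2ccccc2)c(OCc2ccccc2)c1)c1cc(OCc2ccccc2)c(OCc2ccccc2)c(OCc2ccccc2)c1 | intermediate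
10 | 4β-[2,6-bis(benzyloxy)-4-hydroxyphenyl]-5,7,3',4'-tetra-O-benzylepicatechin 3-O-[3,4,5-tris(benzyloxy)benzoate] | O=C(O[C@@H]1[C@@H](c2c(OCc3ccccc3)cc(O)cc2OCc3ccccc3)c2c(OCc3ccccc3)cc(OCc3ccccc3)cc2O[C@@H]1c1ccc(OCc2ccccc2)c(OCc2ccccc2)c1)c1cc(OCc2ccccc2)c(OCc2ccccc2)c(OCc2ccccc2)c1 | intermediate
11 | 3,4-bis(benzyloxy)benzyl chloride | ClCc1ccc(OCc2ccccc2)c(OCc2ccccc2)c1 | starting material
12 | 3,4-bis(benzyloxy)benzyl phenyl sulfide | C(Sc1ccccc1)c1ccc(OCc2ccccc2)c(OCc2ccccc2)c1 | intermediate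
13 | α-chloro-3,4-bis(benzyloxy)benzyl phenyl sulfide (racemic) | ClC(Sc1ccccc1)c1ccc(OCc2ccccc2)c(OCc2ccccc2)c1 | intermediate (not isolated)
14 | O,S-acetal of 10: ring-D O–CH(SPh)[3,4-bis(benzyloxy)phenyl], both epimers at the acetal carbon | O=C(O[C@@H]1[C@@H](c2c(OCc3ccccc3)cc(OC(Sc3ccccc3)c3ccc(OCc4ccccc4)c(OCc4ccccc4)c3)cc2OCc3ccccc3)c2c(OCc3ccccc3)cc(OCc3ccccc3)cc2O[C@@H]1c1ccc(OCc2ccccc2)c(OCc2ccccc2)c1)c1cc(OCc2ccccc2)c(OCc2ccccc2)c(OCc2ccccc2)c1 | intermediate
15 | (1S,2R)-(+)-trans-2-phenylcyclohexanol | O[C@H]1CCCC[C@@H]1c1ccccc1 | starting material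
16 | sodium (1S,2R)-2-phenylcyclohexanolate | [Na+].[O-][C@H]1CCCC[C@@H]1c1ccccc1 | intermediate (not isolated)
17 | allyl (1S,2R)-2-phenylcyclohexyl ether | C=CCO[C@H]1CCCC[C@@H]1c1ccccc1 | intermediate
18 | 3-{[(1S,2R)-2-phenylcyclohexyloxy]methyl}-1,2,4-trioxolane | O1OC(CO[C@H]2CCCC[C@@H]2c2ccccc2)OC1 | intermediate (not isolated)
19 | 2-[(1S,2R)-2-phenylcyclohexyloxy]acetaldehyde | O=CCO[C@H]1CCCC[C@@H]1c1ccccc1 | intermediate
20 | potassium (Z)-2-[(1S,2R)-2-phenylcyclohexyloxy]ethenolate | [K+].[O-]/C=C\O[C@H]1CCCC[C@@H]1c1ccccc1 | intermediate (not isolated)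
21 | (Z)-2-[(1S,2R)-2-phenylcyclohexyloxy]vinyl 3,4,5-tris(benzyloxy)benzoate | O=C(O/C=C\O[C@H]1CCCC[C@@H]1c1ccccc1)c1cc(OCc2ccccc2)c(OCc2ccccc2)c(OCc2ccccc2)c1 | intermediate
22 | (E)-aryl oxocarbenium triflate, ring-D O(+)=CH[3,4-bis(benzyloxy)phenyl] | O=C(O[C@@H]1[C@@H](c2c(OCc3ccccc3)cc(/[O+]=C/c3ccc(OCc4ccccc4)c(OCc4ccccc4)c3)cc2OCc3ccccc3)c2c(OCc3ccccc3)cc(OCc3ccccc3)cc2O[C@@H]1c1ccc(OCc2ccccc2)c(OCc2ccccc2)c1)c1cc(OCc2ccccc2)c(OCc2ccccc2)c(OCc2ccccc2)c1.[O-]S(=O)(=O)C(F)(F)F | intermediate (not isolated)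
23 | alkoxycarbenium triflate after C2–C3 bond formation, ring-D O–CH(Ar)–CH(O-galloyl)–CH=O(+)–auxiliary | O=C(O[C@@H]1[C@@H](c2c(OCc3ccccc3)cc(O[C@H](c3ccc(OCc4ccccc4)c(OCc4ccccc4)c3)[C@H](OC(=O)c3cc(OCc4ccccc4)c(OCc4ccccc4)c(OCc4ccccc4)c3)C=[O+][C@H]3CCCC[C@@H]3c3ccccc3)cc2OCc3ccccc3)c2c(OCc3ccccc3)cc(OCc3ccccc3)cc2O[C@@H]1c1ccc(OCc2ccccc2)c(OCc2ccccc2)c1)c1cc(OCc2ccccc2)c(OCc2ccccc2)c(OCc2ccccc2)c1.[O-]S(=O)(=O)C(F)(F)F | intermediate (not isolated)
24 | per-O-benzyl epicatechin-3-O-gallate-(4β→6)-[4-((1S,2R)-2-phenylcyclohexyloxy)epicatechin-3-O-gallate], lower unit all-cis | O=C(O[C@@H]1[C@@H](c2c(OCc4ccccc4)cc3c(c2OCc4ccccc4)[C@@H](O[C@H]4CCCC[C@@H]4c4ccccc4)[C@@H](OC(=O)c4cc(OCc5ccccc5)c(OCc5ccccc5)c(OCc5ccccc5)c4)[C@@H](c4ccc(OCc5ccccc5)c(OCc5ccccc5)c4)O3)c2c(OCc3ccccc3)cc(OCc3ccccc3)cc2O[C@@H]1c1ccc(OCc2ccccc2)c(OCc2ccccc2)c1)c1cc(OCc2ccccc2)c(OCc2ccccc2)c(OCc2ccccc2)c1 | intermediate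
25 | per-O-benzyl epicatechin-3-O-gallate-(4β→6)-epicatechin-3-O-gallate | O=C(O[C@@H]1[C@@H](c2c(OCc4ccccc4)cc3c(c2OCc4ccccc4)C[C@@H](OC(=O)c4cc(OCc5ccccc5)c(OCc5ccccc5)c(OCc5ccccc5)c4)[C@@H](c4ccc(OCc5ccccc5)c(OCc5ccccc5)c4)O3)c2c(OCc3ccccc3)cc(OCc3ccccc3)cc2O[C@@H]1c1ccc(OCc2ccccc2)c(OCc2ccccc2)c1)c1cc(OCc2ccccc2)c(OCc2ccccc2)c(OCc2ccccc2)c1 | intermediate
26 | procyanidin B-5 3,3'-di-O-gallate | O=C(O[C@@H]1[C@@H](c2c(O)cc3c(c2O)C[C@@H](OC(=O)c2cc(O)c(O)c(O)c2)[C@@H](c2ccc(O)c(O)c2)O3)c2c(O)cc(O)cc2O[C@@H]1c1ccc(O)c(O)c1)c1cc(O)c(O)c(O)c1 | target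

**Total step count:** 15
**Longest linear sequence:** 9 steps (1, 2, 4, 6, 7, 9, 13, 14, 15)

**Steps most likely to fail**

Step 13. The first C–C bond formation may show poor facial or endo/exo selectivity, or cations 22 and 23 may be captured by A-ring carbons of a second molecule instead of by 21 and ring D. The fallback uses known chemistry, halogen blocking of C8. It sets out from 2, 5 and 6. Compound 2 is brominated with NBS (CH2Cl2, −78 °C to rt) at its most nucleophilic carbon to give 8-bromo-5,7,3',4'-tetra-O-benzyl-(–)-epicatechin F1. Acylation with 5 (Et3N, DMAP) gives 8-bromo-5,7,3',4'-tetra-O-benzylepicatechin 3-O-[3,4,5-tris(benzyloxy)benzoate] F2. TMSOTf-mediated Friedel–Crafts coupling of F2 with 6, in which C6 is the only free carbon of the nucleophile's A ring, gives the 8-bromo derivative of 25 F3. Hydrogenolysis over Pd(OH)2/C with Et3N removes the bromine and all benzyl groups, and the fallback comes back to the route at 26.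

Step 14. The C4 cation may be captured by an aromatic carbon of a second molecule (oligomerisation), hydride may be delivered to the gallate-derived dioxolenium carbon instead of C4, or acid may cleave the interflavan bond. The fallback replaces hydride capture with thiol capture and a neutral radical reduction. It sets out from 24. PhSH (5 equiv) with cat. TMSOTf at −78 °C (thiolysis of a flavan 4-ether) gives the 4-phenylthio analogue of 25 (3,4-trans) F4, because the thiol traps the cation much faster than a silane does. Bu3SnH/AIBN in toluene at 80 °C then cleaves the benzylic C–S bond homolytically, and the fallback comes back to the route at 25.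

Step 6. The C4 cation may attack a carbon ortho to the silyloxy group (wrong ring-D substitution pattern), or the silyl group may be lost under the Lewis acid. The fallback removes the regiochemical question by symmetry. It sets out from 6, which is coupled with excess phloroglucinol (BF3·OEt2, THF–CH2Cl2), whose three CH carbons are equivalent, to give the 4β-(2,4,6-trihydroxyphenyl) adduct F5. TIPSCl (1 equiv, imidazole) silylates the only unhindered hydroxyl, para to the flavanyl group, to give the 4β-[2,6-dihydroxy-4-(triisopropylsilyloxy)phenyl] adduct F6. BnBr/K2CO3 then benzylates the two remaining phenols, and the fallback comes back to the route at 9.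

**Further compounds**
F1 | step 13 | 8-bromo-5,7,3',4'-tetra-O-benzyl-(–)-epicatechin | O[C@@H]1Cc2c(OCc3ccccc3)cc(OCc3ccccc3)c(Br)c2O[C@@H]1c1ccc(OCc2ccccc2)c(OCc2ccccc2)c1
F2 | step 13 | 8-bromo-5,7,3',4'-tetra-O-benzylepicatechin 3-O-[3,4,5-tris(benzyloxy)benzoate] | O=C(O[C@@H]1Cc2c(OCc3ccccc3)cc(OCc3ccccc3)c(Br)c2O[C@@H]1c1ccc(OCc2ccccc2)c(OCc2ccccc2)c1)c1cc(OCc2ccccc2)c(OCc2ccccc2)c(OCc2ccccc2)c1
F3 | step 13 | 8-bromo derivative of 25 (bromine on C8 of the lower unit) | O=C(O[C@@H]1[C@@H](c2c(OCc4ccccc4)c(Br)c3c(c2OCc4ccccc4)C[C@@H](OC(=O)c4cc(OCc5ccccc5)c(OCc5ccccc5)c(OCc5ccccc5)c4)[C@@H](c4ccc(OCc5ccccc5)c(OCc5ccccc5)c4)O3)c2c(OCc3ccccc3)cc(OCc3ccccc3)cc2O[C@@H]1c1ccc(OCc2ccccc2)c(OCc2ccccc2)c1)c1cc(OCc2ccccc2)c(OCc2ccccc2)c(OCc2ccccc2)c1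
F4 | step 14 | 4-phenylthio analogue of 25 (lower unit 2,3-cis-3,4-trans) | O=C(O[C@@H]1[C@@H](c2c(OCc4ccccc4)cc3c(c2OCc4ccccc4)[C@H](Sc4ccccc4)[C@@H](OC(=O)c4cc(OCc5ccccc5)c(OCc5ccccc5)c(OCc5ccccc5)c4)[C@@H](c4ccc(OCc5ccccc5)c(OCc5ccccc5)c4)O3)c2c(OCc3ccccc3)cc(OCc3ccccc3)cc2O[C@@H]1c1ccc(OCc2ccccc2)c(OCc2ccccc2)c1)c1cc(OCc2ccccc2)c(OCc2ccccc2)c(OCc2ccccc2)c1
F5 | step 6 | 4β-(2,4,6-trihydroxyphenyl)-5,7,3',4'-tetra-O-benzylepicatechin 3-O-[3,4,5-tris(benzyloxy)benzoate] | O=C(O[C@@H]1[C@@H](c2c(O)cc(O)cc2O)c2c(OCc3ccccc3)cc(OCc3ccccc3)cc2O[C@@H]1c1ccc(OCc2ccccc2)c(OCc2ccccc2)c1)c1cc(OCc2ccccc2)c(OCc2ccccc2)c(OCc2ccccc2)c1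
F6 | step 6 | 4β-[2,6-dihydroxy-4-(triisopropylsilyloxy)phenyl]-5,7,3',4'-tetra-O-benzylepicatechin 3-O-[3,4,5-tris(benzyloxy)benzoate] | O=C(O[C@@H]1[C@@H](c2c(O)cc(O[Si](C(C)C)(C(C)C)C(C)C)cc2O)c2c(OCc3ccccc3)cc(OCc3ccccc3)cc2O[C@@H]1c1ccc(OCc2ccccc2)c(OCc2ccccc2)c1)c1cc(OCc2ccccc2)c(OCc2ccccc2)c(OCc2ccccc2)c1
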